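## The problem

Germacrane numbering is used throughout: C10 is the ether carbon bearing CH3 C14, C9 the ester CH, C8 the lactone O–CH, C7 the lactone C–CH, C6 a CH2, C5 the ether CH, C4 the CH bearing CH3 C15, C3–C1 the CH2 chain back to C10, and C11/C12/C13 the lactone alkene carbon, carbonyl and exocyclic CH2; ring B is the oxepane O/C5–C10 and ring C the oxepane O/C10/C1–C5. The target 28 is a ten-membered carbocycle bridged between C5 and C10 by oxygen (an 11-oxabicyclo[4.4.1]undecane), with a trans-fused α-methylene-γ-lactone on C7/C8 and an isovalerate on C9. It has six stereocentres: four contiguous ones on ring B (C7, C8, C9 and the fully substituted ether carbon C10), the bridgehead C5, whose configuration follows from C10 once the oxygen bridge exists, and C4, which can be corrected by epimerisation as long as C5 is a carbonyl carbon. On the chair of a six-carbon precursor of ring B that keeps the C7 branch equatorial, the C8 and C9 oxygens and the C1 chain on C10 are equatorial and only C14 is axial; C8 and C9 therefore call for enolate oxidation and axial hydride delivery, and C10 for a stereospecific transfer, not for trans-diaxial epoxide opening or a cis-selective enolate alkylation. The exocyclic enoate (a Michael and radical acceptor) and the C9 ester cannot be present in any organometallic, enolate, hydride or single-electron step, so both come last and C11–C13 must travel as an isopropenyl group that every oxidant on the way has to spare. The enabling feature is that C5–C10, with C14 on C10 and the three-carbon branch on C7, is the carvone skeleton with one oxygen inserted between C5 and C10: ring B can be carried as an ε-lactone with C5 as acyl carbon and the C1–C4 chain on the alkoxy carbon C10, so the only missing skeletal bond is C4–C5, and attack of C4 on the lactone carbonyl gives the bridged hemiketal, that is ring C and the ten-membered ring together.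

## Retrosynthesis

**Ester and lactone (28 ⇒ 26 + 27 ⇒ 23 ⇒ 22).** The C9–O acyl bond is cut first, to hydroxy lactone 26 and isovaleric anhydride 27. The lactone C12–O8 bond and the C12 oxidation level are cut next, back to allylic alcohol 23 and then to the isopropenyl diol 22. Cutting C7–C11 instead would discard a stereocentre and a C–C bond that the starting terpene supplies. The precursor 22 has no electrophilic alkene and no ester. The forward reactions must oxidise the isopropenyl methyl group, lactonise onto O8 rather than O9 (five-membered against bridged six-membered ring), and acylate a hindered secondary alcohol.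

**Bridgehead C5–H (22 ⇒ 21 ⇒ 20).** The C5–H bond is traced to the C5–OH of bridged hemiketal 20; the silyl ethers of 21 are the protected form of 22. A hemiketal at C5 is what an acyl substitution leaves, and its reduction cannot give a wrong C5 epimer because C5 is a bridgehead. The forward step must ionise a bridgehead hemiketal without touching the isopropenyl group or the silyl ethers, which is why acetal-type protecting groups are excluded.

**Key cut C4–C5 (20 ⇒ 17).** Of the ring bonds of the bicycle only C4–C5 joins a carbon that can be a nucleophile (C4, from a C–I bond) to one that is already an acyl carbon in a simple monocycle (C5 of ε-lactone 17). Cutting C1–C10 or an ether C–O bond would demand a ten-membered ring closure or a transannular etherification with free choice of C10 configuration. The precursor is monocyclic with four stereocentres, all on one ring. The forward step asks a secondary organosamarium to close a seven-membered ring onto the lactone carbonyl and leaves C4 to equilibration.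

**Chain terminus (17 ⇒ 16 ⇒ 15 ⇒ 14).** The C4–I bond comes from the C4 carbinol 16, that from methyl ketone 15, and that from the terminal alkene of 14. A terminal alkene is the one C4 precursor that survives Grignard formation, Lewis acids and enolate chemistry without a protecting group and creates no early epimer mixture. The forward steps need a Markovnikov oxidation that ignores the isopropenyl group and a ketone reduction that spares the lactone.

**Ring oxygen (14 ⇒ 13).** The C10–O bond is cut to the C5–C10 bond of cyclohexanone 13 (Baeyer–Villiger oxidation). Lactonisation of a seco acid onto a tertiary alcohol is the weaker neighbour. The forward step must insert oxygen on the quaternary side and must not epoxidise two isolated alkenes, which rules out peracids.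

**C8 and C9 oxygens (13 ⇒ 12 ⇒ 11 ⇒ 10 ⇒ 9 ⇒ 7).** The C8–O bond is cut to an enolate of the C9 ketone 7 and the C9–H bond to a hydride. The neighbour, anti-dihydroxylation of a C8=C9 alkene, would open the epoxide trans-diaxially and give the other trans-diol, and would compete with the isopropenyl group. With C10 quaternary the C9 ketone enolises only toward C8, the oxidant enters anti to the C7 branch, and hydride then enters axially opposite the axial C14. C5 is held as a silyl ether meanwhile, because a C5/C9 diketone would have a mirror plane through C10 and C7 and lose the chirality.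

**Quaternary C10 (7 ⇒ 6 ⇒ 5 ⇒ 4 ⇒ 1 + 2).** The C10–C1 bond is cut by a 1,2-shift: in epoxy alcohol 5 the pentenyl group sits on C9, and it is put there by addition of the Grignard reagent 3 (from 5-bromopent-1-ene 2) to the carbonyl of (S)-carvone 1. Direct alkylation of a carvone-derived C10 enolate is shorter, but axial attack places the incoming chain cis to the isopropenyl group, the wrong C10 epimer. The shift is stereospecific: the chain adds trans to the isopropenyl group, the hydroxyl directs the epoxide to the other face, and the chain migrates on its own face. It also delivers the C9 ketone and the C5 oxygen needed above. Carvone's carbonyl carbon becomes C9, its methyl-bearing carbon C10, its β-carbon C5 and its isopropenyl-bearing carbon C7, which requires the (S)-enantiomer.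

## Roads not taken

**Alternative 1:** The cut is at C4–C15 and C5–C6 on a six-membered ring holding C10 (as carbonyl) and C1–C5. In the forward step Cu(OTf)2 with a BINOL-derived phosphoramidite catalyses addition of Zn(CH3)2 to the parent cyclohexenone, and the zinc enolate is allylated under Pd(PPh3)4 to give A1.
- Merits: one catalytic operation sets C4 and C5 (trans) under reagent control, with C15 in place from the start.
- Weak points: no ring of 28 is formed. The C5–C10 bond of A1 must later be broken by oxygen insertion, and the whole of ring B, with C7, C8, C9 and the oxygenated quaternary C10, remains to be built onto a lactone carbonyl, including a medium-ring closure.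
- Comparison: this road is better at C4, which the chosen plan leaves to equilibration. The chosen plan sets against it four contiguous centres from substrate control on a carvone ring and closure of ring C and the carbocycle in one step.

**Alternative 2:** The cut is at O–C10 and C10–C1. A copper carbenoid from a C10 diazo ketone is captured by the oxygen of a vinyl oxetane, and the ylide undergoes a [2,3]-shift to give A2.
- Merits: two bonds, both oxepanes and the quaternary centre arise in one step with the lactone ring already present. In bond-forming power per step this road is superior, and that has to be conceded.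
- Weak points: the precursor (a stereodefined vinyl oxetane tethered to a methyl-substituted diazo ketone) is long to make. The methyl-bearing carbenoid can divert by 1,2-hydride shift, [1,2]-shift competes with the [2,3]-shift, and the face of C10 is not obviously controlled. C9 ketone reduction, alkene saturation and methylenation still follow.
- Comparison: the chosen plan sets against it a precursor assembled from a cheap terpene by substrate-controlled steps and a cyclisation of a well-documented type.

**Alternative 3:** The cut is at C7–C11. Rh2(OAc)4 decomposes a C8 diazophosphonoacetate and the carbenoid inserts into C7–H to give A3, which a Horner–Wadsworth–Emmons reaction with formaldehyde would convert into the methylene lactone.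
- Merits: the exocyclic alkene comes from a clean olefination with no allylic oxidation, and the ester is already in place. This endgame is better than steps 17 and 18 of the chosen route.
- Weak points: the bridged core must be made without the C7 branch, so carvone cannot supply it and C7 cannot control C8. C7–H competes with C9–H (both give five-membered lactones), and such insertions prefer cis ring fusion where trans is needed.
- Comparison: the chosen plan sets against it that the C7–C11 bond and its configuration come with the starting material and that no C–H selectivity question arises.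

Key step: step 14

Remark on the chemistry: C4 of 16–19 is carried as a mixture of epimers, since its configuration is erased at the radical stage of step 14 and reset by equilibration; 20 is written in its closed hemiketal form, which is in equilibrium with the ten-membered 5-keto 10-hydroxy tautomer.

## Route

Step 1
Reactants: 1 (S)-carvone; 2 5-bromopent-1-ene
Product: 4 (1S,5S)-2-methyl-1-(pent-4-en-1-yl)-5-(prop-1-en-2-yl)cyclohex-2-en-1-ol, via pent-4-enylmagnesium bromide 3 (not isolated)
Conditions: 2, Mg, THF, rt; then 1, −78 to 0 °C; H2O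
Reagents that add atoms: none
Why: Grignard 1,2-addition to the enone carbonyl; attack on the half-chair is axial and anti to the pseudo-equatorial isopropenyl group (the sense of hydride delivery that gives cis-carveol), which should place the pentenyl group trans and the hydroxyl cis to the isopropenyl group, the minor C9 epimer being removed by chromatography.

Step 2
Reactants: 4 (1S,5S)-2-methyl-1-(pent-4-en-1-yl)-5-(prop-1-en-2-yl)cyclohex-2-en-1-ol
Product: 5 (1R,2S,4S,6R)-1-methyl-2-(pent-4-en-1-yl)-4-(prop-1-en-2-yl)-7-oxabicyclo[4.1.0]heptan-2-ol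
Conditions: VO(acac)2 (cat.), t-BuOOH, toluene, rt
Reagents that add atoms: tert-butyl hydroperoxide, CC(C)(C)OO
Why: Hydroxyl-directed epoxidation of the allylic alcohol: the vanadium alkoxide delivers oxygen to C10=C5 syn to the hydroxyl, hence anti to the pentenyl group, and leaves the two undirected alkenes untouched.

Step 3
Reactants: 5 (1R,2S,4S,6R)-1-methyl-2-(pent-4-en-1-yl)-4-(prop-1-en-2-yl)-7-oxabicyclo[4.1.0]heptan-2-ol
Product: 6 (2S,3R,5S)-3-hydroxy-2-methyl-2-(pent-4-en-1-yl)-5-(prop-1-en-2-yl)cyclohexan-1-one
Conditions: BF3·OEt2, CH2Cl2, −78 °C; aq. NaHCO3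
Reagents that add atoms: none
Why: Semipinacol rearrangement of a 2,3-epoxy alcohol: the epoxide ionises at tertiary C10 and the pentenyl group, pseudo-axial on C9 and antiperiplanar to the breaking C10–O bond, shifts to C10 with inversion while C9 becomes the ketone. The shift is suprafacial, so the chain stays trans and C14 ends cis to the isopropenyl group; the former epoxide oxygen remains on C5 as a hydroxyl whose configuration is lost later on oxidation.

Step 4
Reactants: 6 (2S,3R,5S)-3-hydroxy-2-methyl-2-(pent-4-en-1-yl)-5-(prop-1-en-2-yl)cyclohexan-1-one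
Product: 7 (2S,3R,5S)-2-methyl-2-(pent-4-en-1-yl)-5-(prop-1-en-2-yl)-3-[(triethylsilyl)oxy]cyclohexan-1-one
Conditions: Et3SiCl, imidazole, DMF, 0 °C to rt
Reagents that add atoms: chlorotriethylsilane, CC[Si](Cl)(CC)CC
Why: Silylation of the secondary aldol hydroxyl; it blocks retro-aldol cleavage of C5–C10 in the enolate step and keeps C5 distinguishable from C9.

Step 5
Reactants: 7 (2S,3R,5S)-2-methyl-2-(pent-4-en-1-yl)-5-(prop-1-en-2-yl)-3-[(triethylsilyl)oxy]cyclohexan-1-one
Product: 9 (2S,3R,5R,6R)-6-hydroxy-2-methyl-2-(pent-4-en-1-yl)-5-(prop-1-en-2-yl)-3-[(triethylsilyl)oxy]cyclohexan-1-one, via potassium enolate 8 (not isolated)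
Conditions: KN(SiMe3)2, THF, −78 °C; 2-(benzenesulfonyl)-3-phenyloxaziridine, −78 °C; AcOH
Reagents that add atoms: 2-(benzenesulfonyl)-3-phenyloxaziridine, O=S(=O)(c1ccccc1)N1OC1c1ccccc1
Why: Enolate hydroxylation with an N-sulfonyloxaziridine; the ketone can enolise only toward C8 because C10 is quaternary, and the oxidant enters anti to the adjacent C7 isopropenyl group, giving the trans, equatorial C8 hydroxyl, which is also the more stable epimer and spares the alkenes.

Step 6
Reactants: 9 (2S,3R,5R,6R)-6-hydroxy-2-methyl-2-(pent-4-en-1-yl)-5-(prop-1-en-2-yl)-3-[(triethylsilyl)oxy]cyclohexan-1-one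
Product: 10 (1R,2R,3R,4R,6R)-3-methyl-3-(pent-4-en-1-yl)-6-(prop-1-en-2-yl)-4-[(triethylsilyl)oxy]cyclohexane-1,2-diol
Conditions: NaBH4, MeOH, −20 to 0 °C
Reagents that add atoms: none
Why: Borohydride reduction; in the chair with the isopropenyl group, the C8 hydroxyl, the silyloxy group and the chain equatorial and C14 axial, hydride attacks C9 axially from the face opposite the axial methyl, giving the equatorial C9 hydroxyl trans to O8 and cis to C14.

Step 7
Reactants: 10 (1R,2R,3R,4R,6R)-3-methyl-3-(pent-4-en-1-yl)-6-(prop-1-en-2-yl)-4-[(triethylsilyl)oxy]cyclohexane-1,2-diol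
Product: 11 the 1,2-bis(tert-butyldimethylsilyl) ether of 10 (configuration as in 10)
Conditions: TBSOTf, 2,6-lutidine, CH2Cl2, 0 °C to rt
Reagents that add atoms: tert-butyldimethylsilyl trifluoromethanesulfonate, CC(C)(C)[Si](C)(C)OS(=O)(=O)C(F)(F)F
Why: Silyl triflate silylation of both secondary hydroxyls (the neopentyl C9 hydroxyl needs the triflate); these ethers offer no electrophilic site to an organosamarium and should tolerate silane/BF3 at low temperature, unlike acetal-type groups.

Step 8
Reactants: 11 the 1,2-bis(tert-butyldimethylsilyl) ether of 10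
Product: 12 (1R,2S,3R,4R,5R)-3,4-bis[(tert-butyldimethylsilyl)oxy]-2-methyl-2-(pent-4-en-1-yl)-5-(prop-1-en-2-yl)cyclohexan-1-ol
Conditions: PPTS, MeOH/CH2Cl2, rt
Reagents that add atoms: none
Why: Acid-catalysed methanolysis cleaves the triethylsilyl ether much faster than the two hindered tert-butyldimethylsilyl ethers, freeing only the C5 hydroxyl.

Step 9
Reactants: 12 (1R,2S,3R,4R,5R)-3,4-bis[(tert-butyldimethylsilyl)oxy]-2-methyl-2-(pent-4-en-1-yl)-5-(prop-1-en-2-yl)cyclohexan-1-ol
Product: 13 (2R,3R,4R,5R)-3,4-bis[(tert-butyldimethylsilyl)oxy]-2-methyl-2-(pent-4-en-1-yl)-5-(prop-1-en-2-yl)cyclohexan-1-one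
Conditions: 1,1,1-triacetoxy-1,1-dihydro-1,2-benziodoxol-3(1H)-one (DMP), NaHCO3, CH2Cl2, rt
Reagents that add atoms: none
Why: Hypervalent-iodine oxidation of the secondary alcohol under buffered conditions; C10 is quaternary, so nothing can epimerise or eliminate, and C9 is now an ether, so the symmetric 1,3-diketone is never formed.

Step 10
Reactants: 13 (2R,3R,4R,5R)-3,4-bis[(tert-butyldimethylsilyl)oxy]-2-methyl-2-(pent-4-en-1-yl)-5-(prop-1-en-2-yl)cyclohexan-1-one
Product: 14 (4R,5R,6S,7R)-5,6-bis[(tert-butyldimethylsilyl)oxy]-7-methyl-7-(pent-4-en-1-yl)-4-(prop-1-en-2-yl)oxepan-2-one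
Conditions: Me3SiOOSiMe3, SnCl4 (cat.), trans-cyclohexane-1,2-diamine (cat.), 4 Å MS, CH2Cl2, rt
Reagents that add atoms: bis(trimethylsilyl) peroxide, C[Si](C)(C)OO[Si](C)(C)C
Why: Baeyer–Villiger oxidation with a silyl peroxide under Lewis-acid catalysis, conditions that do not epoxidise isolated alkenes as a peracid would; the quaternary C10 migrates in preference to C6H2 and with retention, placing the ring oxygen between C5 and C10.

Step 11
Reactants: 14 (4R,5R,6S,7R)-5,6-bis[(tert-butyldimethylsilyl)oxy]-7-methyl-7-(pent-4-en-1-yl)-4-(prop-1-en-2-yl)oxepan-2-one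
Product: 15 (4R,5R,6S,7R)-5,6-bis[(tert-butyldimethylsilyl)oxy]-7-methyl-7-(4-oxopentyl)-4-(prop-1-en-2-yl)oxepan-2-one
Conditions: PdCl2 (cat.), CuCl, O2 (1 atm), DMF/H2O, rt
Reagents that add atoms: water, O
Why: Wacker oxidation; divalent palladium hydroxypalladates the monosubstituted terminal alkene in the Markovnikov sense far faster than the 1,1-disubstituted isopropenyl group, giving the methyl ketone at C4.

Step 12
Reactants: 15 (4R,5R,6S,7R)-5,6-bis[(tert-butyldimethylsilyl)oxy]-7-methyl-7-(4-oxopentyl)-4-(prop-1-en-2-yl)oxepan-2-one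
Product: 16 (4R,5R,6S,7R)-5,6-bis[(tert-butyldimethylsilyl)oxy]-7-(4-hydroxypentyl)-7-methyl-4-(prop-1-en-2-yl)oxepan-2-one (both C4 epimers)
Conditions: NaBH4, MeOH, 0 °C
Reagents that add atoms: none
Why: Borohydride reduces the methyl ketone and leaves the ε-lactone alone at 0 °C; the new carbinol centre is formed without control, which is immaterial.

Step 13
Reactants: 16 (4R,5R,6S,7R)-5,6-bis[(tert-butyldimethylsilyl)oxy]-7-(4-hydroxypentyl)-7-methyl-4-(prop-1-en-2-yl)oxepan-2-one
Product: 17 (4R,5R,6S,7R)-5,6-bis[(tert-butyldimethylsilyl)oxy]-7-(4-iodopentyl)-7-methyl-4-(prop-1-en-2-yl)oxepan-2-one (both C4 epimers)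
Conditions: I2, PPh3, imidazole, CH2Cl2, 0 °C to rt
Reagents that add atoms: iodine, II
Why: Appel-type iodination of the secondary alcohol through its alkoxyphosphonium salt (SN2, inversion); the neutral conditions preserve the lactone and the silyl ethers.

Step 14
Reactants: 17 (4R,5R,6S,7R)-5,6-bis[(tert-butyldimethylsilyl)oxy]-7-(4-iodopentyl)-7-methyl-4-(prop-1-en-2-yl)oxepan-2-one
Product: 20 (1R,2S,6R,7S,8R,9R)-7,8-bis[(tert-butyldimethylsilyl)oxy]-2,6-dimethyl-9-(prop-1-en-2-yl)-11-oxabicyclo[4.4.1]undecan-1-ol, via alkylsamarium diiodide 18 (not isolated), via samarium hemiketal alkoxide 19 (not isolated)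
Conditions: SmI2 (3 equiv), Fe(acac)3 (cat.), THF, −30 °C to rt; H2O; then K2CO3, MeOH, rt
Reagents that add atoms: none
Why: Two single-electron transfers from divalent samarium, assisted by the iron catalyst, convert the C4–I bond through the secondary radical into alkylsamarium 18, and C4 loses its configuration at this stage. The carbanionic C4 then adds to the lactone carbonyl C5, an intramolecular nucleophilic acyl substitution of the Barbier type; the closest known reaction is the SmI2-promoted cyclisation of iodoalkyl lactones to bicyclic hemiketals and ring-expanded hydroxy ketones, usually run with primary iodides. Ring C (O, C10, C1–C5) closes by 7-exo-trig attack, the tether being the four-carbon chain on C10 and the ring oxygen. The tetrahedral adduct 19 is already the alkoxide of the bridged hemiketal, so the ten-membered carbocycle appears in the same step, in equilibrium with the 5-keto 10-alkoxide. C5 becomes a bridgehead, so its configuration is dictated by C10. C4 is set thermodynamically: it is α to the carbonyl of the ring-opened tautomer, and the carbonate treatment should favour the epimer with C15 anti to C6 on the outer face. The step needs only that the organosamarium finds no other electrophile, which is secured because the lactone is the sole carbonyl and O8 and O9 are silyl ethers. The HMPA-free conditions are chosen so that the ketone tautomer is not reduced further.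

Step 15
Reactants: 20 (1R,2S,6R,7S,8R,9R)-7,8-bis[(tert-butyldimethylsilyl)oxy]-2,6-dimethyl-9-(prop-1-en-2-yl)-11-oxabicyclo[4.4.1]undecan-1-ol
Product: 21 (1R,2S,3R,4R,6R,7S)-2,3-bis[(tert-butyldimethylsilyl)oxy]-1,7-dimethyl-4-(prop-1-en-2-yl)-11-oxabicyclo[4.4.1]undecane
Conditions: Et3SiH, BF3·OEt2, CH2Cl2, −78 to −20 °C
Reagents that add atoms: none
Why: Ionic reduction of a hemiketal: BF3 ionises the C5–OH bond to an oxocarbenium ion held by the bridging oxygen and triethylsilane delivers hydride; at a bridgehead the hydrogen can only take the outer position, so C5 is formed as a single epimer.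

Step 16
Reactants: 21 (1R,2S,3R,4R,6R,7S)-2,3-bis[(tert-butyldimethylsilyl)oxy]-1,7-dimethyl-4-(prop-1-en-2-yl)-11-oxabicyclo[4.4.1]undecane
Product: 22 (1R,2S,3R,4R,6R,7S)-1,7-dimethyl-4-(prop-1-en-2-yl)-11-oxabicyclo[4.4.1]undecane-2,3-diol
Conditions: Bu4NF, THF, rt to 50 °C
Reagents that add atoms: none
Why: Fluoride cleavage of both silyl ethers; the substrate now holds only ethers and an isolated alkene, so the basic fluoride has nothing else to attack.

Step 17
Reactants: 22 (1R,2S,3R,4R,6R,7S)-1,7-dimethyl-4-(prop-1-en-2-yl)-11-oxabicyclo[4.4.1]undecane-2,3-diol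
Product: 23 (1R,2S,3R,4R,6R,7S)-4-(3-hydroxyprop-1-en-2-yl)-1,7-dimethyl-11-oxabicyclo[4.4.1]undecane-2,3-diol
Conditions: SeO2 (cat.), t-BuOOH, CH2Cl2, rt
Reagents that add atoms: tert-butyl hydroperoxide, CC(C)(C)OO
Why: Selenium dioxide allylic hydroxylation (ene reaction, then [2,3]-sigmatropic shift) with the hydroperoxide as reoxidant; on a 1,1-disubstituted alkene the methyl group reacts in preference to the ring methine C7–H, and any enal formed by over-oxidation is the intermediate of the next step.

Step 18
Reactants: 23 (1R,2S,3R,4R,6R,7S)-4-(3-hydroxyprop-1-en-2-yl)-1,7-dimethyl-11-oxabicyclo[4.4.1]undecane-2,3-diol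
Product: 26 (4S,5R,7R,8R,9S,10R)-5,10-epoxy-9-hydroxygermacr-11(13)-en-12,8-olide, via enal 24 (not isolated), via lactol 25 (not isolated)
Conditions: TEMPO (cat.), PhI(OAc)2, CH2Cl2, rt
Reagents that add atoms: none
Why: Oxoammonium-mediated oxidative lactonisation of a 1,4-diol: the primary allylic alcohol is oxidised to enal 24, the C8 hydroxyl closes the five-membered lactol 25 (favoured over the bridged six-membered one through O9), and the lactol is oxidised to the lactone. The hindered secondary C9 hydroxyl is not oxidised, and the trans ring fusion follows from the existing C7 and C8 configurations.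

Step 19
Reactants: 26 (4S,5R,7R,8R,9S,10R)-5,10-epoxy-9-hydroxygermacr-11(13)-en-12,8-olide; 27 isovaleric anhydride
Product: 28 (4S,5R,7R,8R,9S,10R)-5,10-epoxy-9-(3-methylbutanoyloxy)germacr-11(13)-en-12,8-olide (CNP0274454.1)
Conditions: 27, DMAP (cat.), Et3N, CH2Cl2, rt
Reagents that add atoms: none
Why: DMAP-catalysed acylation of the remaining secondary alcohol; it is placed last so that the ester and the methylene lactone never meet a base, a hydride or a reductant.

## Compound list

1 | (S)-carvone, (5S)-2-methyl-5-(prop-1-en-2-yl)cyclohex-2-en-1-one | CC1=CC[C@@H](CC1=O)C(C)=C | starting material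
2 | 5-bromopent-1-ene | C=CCCCBr | starting material
3 | pent-4-en-1-ylmagnesium bromide (formed in the flask) | C=CCCC[Mg]Br | intermediate
4 | (1S,5S)-2-methyl-1-(pent-4-en-1-yl)-5-(prop-1-en-2-yl)cyclohex-2-en-1-ol (chain trans, OH cis to isopropenyl) | C=CCCC[C@@]1(O)C(C)=CC[C@H](C(C)=C)C1 | intermediate
5 | (1R,2S,4S,6R)-1-methyl-2-(pent-4-en-1-yl)-4-(prop-1-en-2-yl)-7-oxabicyclo[4.1.0]heptan-2-ol (epoxide cis to OH) | C=CCCC[C@@]1(O)[C@]2(C)O[C@@H]2C[C@H](C(C)=C)C1 | intermediate
6 | (2S,3R,5S)-3-hydroxy-2-methyl-2-(pent-4-en-1-yl)-5-(prop-1-en-2-yl)cyclohexan-1-one | O=C1[C@@](C)(CCCC=C)[C@H](O)C[C@H](C(C)=C)C1 | intermediate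
7 | (2S,3R,5S)-2-methyl-2-(pent-4-en-1-yl)-5-(prop-1-en-2-yl)-3-[(triethylsilyl)oxy]cyclohexan-1-one | O=C1[C@@](C)(CCCC=C)[C@H](O[Si](CC)(CC)CC)C[C@H](C(C)=C)C1 | intermediate
8 | potassium enolate of 7 (C8=C9 enolate, formed in the flask) | [K+].[O-]C=1[C@@](C)(CCCC=C)[C@H](O[Si](CC)(CC)CC)C[C@H](C(C)=C)C=1 | intermediate
9 | (2S,3R,5R,6R)-6-hydroxy-2-methyl-2-(pent-4-en-1-yl)-5-(prop-1-en-2-yl)-3-[(triethylsilyl)oxy]cyclohexan-1-one | O=C1[C@@](C)(CCCC=C)[C@H](O[Si](CC)(CC)CC)C[C@H](C(C)=C)[C@H]1O | intermediate
10 | (1R,2R,3R,4R,6R)-3-methyl-3-(pent-4-en-1-yl)-6-(prop-1-en-2-yl)-4-[(triethylsilyl)oxy]cyclohexane-1,2-diol | O[C@@H]1[C@@](C)(CCCC=C)[C@H](O[Si](CC)(CC)CC)C[C@H](C(C)=C)[C@H]1O | intermediate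
11 | 1,2-bis(tert-butyldimethylsilyl) ether of 10 | CC(C)(C)[Si](C)(C)O[C@@H]1[C@@](C)(CCCC=C)[C@H](O[Si](CC)(CC)CC)C[C@H](C(C)=C)[C@H]1O[Si](C)(C)C(C)(C)C | intermediate
12 | (1R,2S,3R,4R,5R)-3,4-bis[(tert-butyldimethylsilyl)oxy]-2-methyl-2-(pent-4-en-1-yl)-5-(prop-1-en-2-yl)cyclohexan-1-ol | CC(C)(C)[Si](C)(C)O[C@@H]1[C@@](C)(CCCC=C)[C@H](O)C[C@H](C(C)=C)[C@H]1O[Si](C)(C)C(C)(C)C | intermediate
13 | (2R,3R,4R,5R)-3,4-bis[(tert-butyldimethylsilyl)oxy]-2-methyl-2-(pent-4-en-1-yl)-5-(prop-1-en-2-yl)cyclohexan-1-one | CC(C)(C)[Si](C)(C)O[C@@H]1[C@@](C)(CCCC=C)C(=O)C[C@H](C(C)=C)[C@H]1O[Si](C)(C)C(C)(C)C | intermediate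
14 | (4R,5R,6S,7R)-5,6-bis[(tert-butyldimethylsilyl)oxy]-7-methyl-7-(pent-4-en-1-yl)-4-(prop-1-en-2-yl)oxepan-2-one | CC(C)(C)[Si](C)(C)O[C@@H]1[C@@](C)(CCCC=C)OC(=O)C[C@H](C(C)=C)[C@H]1O[Si](C)(C)C(C)(C)C | intermediate
15 | (4R,5R,6S,7R)-5,6-bis[(tert-butyldimethylsilyl)oxy]-7-methyl-7-(4-oxopentyl)-4-(prop-1-en-2-yl)oxepan-2-one | CC(C)(C)[Si](C)(C)O[C@@H]1[C@@](C)(CCCC(C)=O)OC(=O)C[C@H](C(C)=C)[C@H]1O[Si](C)(C)C(C)(C)C | intermediate
16 | (4R,5R,6S,7R)-5,6-bis[(tert-butyldimethylsilyl)oxy]-7-(4-hydroxypentyl)-7-methyl-4-(prop-1-en-2-yl)oxepan-2-one, both C4 epimers | CC(C)(C)[Si](C)(C)O[C@@H]1[C@@](C)(CCCC(C)O)OC(=O)C[C@H](C(C)=C)[C@H]1O[Si](C)(C)C(C)(C)C | intermediate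
17 | (4R,5R,6S,7R)-5,6-bis[(tert-butyldimethylsilyl)oxy]-7-(4-iodopentyl)-7-methyl-4-(prop-1-en-2-yl)oxepan-2-one, both C4 epimers | CC(C)(C)[Si](C)(C)O[C@@H]1[C@@](C)(CCCC(C)I)OC(=O)C[C@H](C(C)=C)[C@H]1O[Si](C)(C)C(C)(C)C | intermediate
18 | alkylsamarium diiodide from 17 (C4–Sm, formed in the flask) | CC(C)(C)[Si](C)(C)O[C@@H]1[C@@](C)(CCCC(C)[Sm](I)I)OC(=O)C[C@H](C(C)=C)[C@H]1O[Si](C)(C)C(C)(C)C | intermediate
19 | samarium alkoxide of hemiketal 20 (C4 epimers, formed in the flask) | CC(=C)[C@H]1C[C@@]2(O[Sm](I)I)O[C@](C)(CCCC2C)[C@@H](O[Si](C)(C)C(C)(C)C)[C@@H]1O[Si](C)(C)C(C)(C)C | intermediate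
20 | (1R,2S,6R,7S,8R,9R)-7,8-bis[(tert-butyldimethylsilyl)oxy]-2,6-dimethyl-9-(prop-1-en-2-yl)-11-oxabicyclo[4.4.1]undecan-1-ol (C5 bridgehead hemiketal) | CC(=C)[C@H]1C[C@@]2(O)O[C@](C)(CCC[C@@H]2C)[C@@H](O[Si](C)(C)C(C)(C)C)[C@@H]1O[Si](C)(C)C(C)(C)C | intermediate
21 | (1R,2S,3R,4R,6R,7S)-2,3-bis[(tert-butyldimethylsilyl)oxy]-1,7-dimethyl-4-(prop-1-en-2-yl)-11-oxabicyclo[4.4.1]undecane | CC(=C)[C@H]1C[C@H]2O[C@](C)(CCC[C@@H]2C)[C@@H](O[Si](C)(C)C(C)(C)C)[C@@H]1O[Si](C)(C)C(C)(C)C | intermediate
22 | (1R,2S,3R,4R,6R,7S)-1,7-dimethyl-4-(prop-1-en-2-yl)-11-oxabicyclo[4.4.1]undecane-2,3-diol | CC(=C)[C@H]1C[C@H]2O[C@](C)(CCC[C@@H]2C)[C@@H](O)[C@@H]1O | intermediate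
23 | (1R,2S,3R,4R,6R,7S)-4-(3-hydroxyprop-1-en-2-yl)-1,7-dimethyl-11-oxabicyclo[4.4.1]undecane-2,3-diol | C=C(CO)[C@H]1C[C@H]2O[C@](C)(CCC[C@@H]2C)[C@@H](O)[C@@H]1O | intermediate
24 | enal from 23 (C12 aldehyde, formed in the flask) | C=C(C=O)[C@H]1C[C@H]2O[C@](C)(CCC[C@@H]2C)[C@@H](O)[C@@H]1O | intermediate
25 | 12,8-lactol from 24 (C12 epimers, formed in the flask) | C=C1C(O)O[C@@H]2[C@@H]1C[C@H]1O[C@](C)(CCC[C@@H]1C)[C@H]2O | intermediate
26 | (4S,5R,7R,8R,9S,10R)-5,10-epoxy-9-hydroxygermacr-11(13)-en-12,8-olide | C=C1C(=O)O[C@@H]2[C@@H]1C[C@H]1O[C@](C)(CCC[C@@H]1C)[C@H]2O | intermediate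
27 | isovaleric anhydride (3-methylbutanoic anhydride) | CC(C)CC(=O)OC(=O)CC(C)C | starting material
28 | CNP0274454.1, (4S,5R,7R,8R,9S,10R)-5,10-epoxy-9-(3-methylbutanoyloxy)germacr-11(13)-en-12,8-olide | C=C1C(=O)O[C@@H]2[C@@H]1C[C@H]1O[C@](C)(CCC[C@@H]1C)[C@H]2OC(=O)CC(C)C | target

## Step count and least certain steps

Total step count: 19. Longest linear sequence: 19 steps, from 1 to 28 (2 enters in step 1 and 27 in step 19).

**Step 14 (key step).** The secondary radical or organosamarium may be quenched (hydrogen abstraction, protonation or elimination) before it closes the seven-membered ring, because this closure by a hindered secondary nucleophile is slower than the five- and six-membered closures usual for the reaction. Incomplete equilibration at C4 is the second concern. Fallback: replace the reductively formed organometallic by a stabilised carbanion. From 17, displacement with PhSO2Na in DMF gives the sulfone lactone F1. KN(SiMe3)2 forms the α-sulfonyl carbanion, which acylates on the lactone carbonyl to give the β-keto sulfone F2 (hemiketal or keto alcohol). SmI2 in THF/MeOH cleaves the C–S bond, and the same carbonate equilibration returns the route at 20.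

**Step 3.** Ring contraction by migration of the C8–C9 ring bond, hydride shift from C5, or elimination from the C10 cation may compete if the epoxide opens before the pentenyl group is aligned; retro-aldol cleavage of 6 on warming is a further loss. Fallback: change the substrate class from the free epoxy alcohol to its silyl ether. From 5, Me3SiCl/imidazole gives the trimethylsilyl ether F3, and TiCl4 in CH2Cl2 at −78 °C triggers the shift; the resulting titanium aldolate is hydrolysed to 6.

**Step 10.** The silyl peroxide may add too slowly to a carbonyl flanked by a quaternary carbon, so that Lewis-acid-induced loss of silyl ethers or ionisation of the tertiary alkyl–oxygen bond of the product takes over. Fallback: accept oxidation of the alkenes and undo it. From 13, excess mCPBA with NaHCO3 gives the bis-epoxy lactone F4 (ring oxygen inserted, both alkenes epoxidised), and Zn/NaI in AcOH/NaOAc deoxygenates both epoxides, returning to 14.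

**Step 15.** Ionisation at the bridgehead gives a twisted oxocarbenium ion that may form slowly, so that reduction of the ring-opened ketone or loss of a silyl ether could outrun it. Fallback: pass through a radical, which tolerates a pyramidal bridgehead. From 20, methyl chlorooxoacetate with DMAP/pyridine gives the hemiketal methyl oxalate F5, and Bu3SnH/AIBN in hot toluene replaces the oxalate by hydrogen to give 21.

**Step 17.** Over-oxidation, attack at the ring methine, or stalling through binding of selenium by the free diol may occur. Fallback: from 22, mCPBA epoxidises the only alkene to the epoxide F6, and Al(OiPr)3 in refluxing toluene isomerises it, by removal of a methyl proton, to allylic alcohol 23.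

## Further compounds

F1 | step 14 | (4R,5R,6S,7R)-7-[4-(benzenesulfonyl)pentyl]-5,6-bis[(tert-butyldimethylsilyl)oxy]-7-methyl-4-(prop-1-en-2-yl)oxepan-2-one, both C4 epimers | CC(C)(C)[Si](C)(C)O[C@@H]1[C@@](C)(CCCC(C)S(=O)(=O)c2ccccc2)OC(=O)C[C@H](C(C)=C)[C@H]1O[Si](C)(C)C(C)(C)C
F2 | step 14 | 2-(benzenesulfonyl) derivative of hemiketal 20 (C4 quaternary, both epimers) | CC(=C)[C@H]1C[C@@]2(O)O[C@](C)(CCCC2(C)S(=O)(=O)c3ccccc3)[C@@H](O[Si](C)(C)C(C)(C)C)[C@@H]1O[Si](C)(C)C(C)(C)C
F3 | step 3 | trimethylsilyl ether of 5 | C=CCCC[C@@]1(O[Si](C)(C)C)[C@]2(C)O[C@@H]2C[C@H](C(C)=C)C1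
F4 | step 10 | bis-epoxide of lactone 14 (chain and isopropenyl alkenes epoxidised, epimers at the new epoxide carbons) | CC(C)(C)[Si](C)(C)O[C@@H]1[C@@](C)(CCCC2CO2)OC(=O)C[C@H](C2(C)CO2)[C@H]1O[Si](C)(C)C(C)(C)C
F5 | step 15 | methyl oxalate of hemiketal 20 | CC(=C)[C@H]1C[C@@]2(OC(=O)C(=O)OC)O[C@](C)(CCC[C@@H]2C)[C@@H](O[Si](C)(C)C(C)(C)C)[C@@H]1O[Si](C)(C)C(C)(C)C
F6 | step 17 | 11,13-epoxide of diol 22 (epimers at C11) | CC1(CO1)[C@H]2C[C@H]3O[C@](C)(CCC[C@@H]3C)[C@@H](O)[C@@H]2O
A1 | alternative 1 | (2R,3S)-2-allyl-3-methylcyclohexan-1-one | O=C1CCC[C@H](C)[C@H]1CC=C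
A2 | alternative 2 | oxa-bridged bicyclic lactone with C9 ketone and C2=C3 alkene | O=C1C[C@H]2C[C@H]3O[C@](C)(C/C=C\[C@@H]3C)C(=O)[C@@H]2O1
A3 | alternative 3 | α-(diethoxyphosphoryl) lactone of the target skeleton | CCOP(=O)(OCC)[C@H]1C(=O)O[C@@H]2[C@@H]1C[C@H]1O[C@](C)(CCC[C@@H]1C)[C@H]2OC(=O)CC(C)C
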